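Under the card's two steps, a first end group stands free, as a link or as the dormant form, so the dormant form in a batch run is the charge less the two read columns.

| setting | winter | summer | dusk | Tuesday's | Sunday's | Monday's | Thursday's | Saturday's |
|---|---|---|---|---|---|---|---|---|
| first end groups | 0.050 M | 0.050 M | 0.050 M | 0.050 M | 0.050 M | 0.050 M | 0.050 M | 0.050 M (fed, over 30 min) |
| second end groups | 0.0525 M | 0.073 M | 0.12 M | 0.0525 M (fed, over 30 min) | 0.0525 M (in portions, 2, over 30 min) | 0.0525 M (fed, over 30 min) | 0.0525 M | 0.0525 M |
| temperature | 10 °C | 25 °C | 10 °C | 25 °C | 25 °C |  |  | 25 °C |
| remark | run made earlier | run made earlier | run made earlier | all else is in the flask from the start; the feed brings no volume worth counting | first portion at the start, last at 30 min | the addition at −15 °C, then warmed to 25 °C; the feed brings no volume worth counting | everything together at the start at −15 °C, warmed to 25 °C at 30 min | all else is in the flask from the start; the feed brings no volume worth counting |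
| time |  |  |  | 40 min | 40 min | 40 min | 40 min | 40 min |

| run | time / min | links / % | first end groups / % |
|---|---|---|---|
| winter | 8.00 | 21.9 | 69.8 |
| winter | 15.0 | 32.2 | 53.4 |
| winter | 25.0 | 43.5 | 38.2 |
| winter | 30.0 | 43.2 | 31.6 |
| winter | 40.0 | 52.3 | 23.1 |
| winter | 50.0 | 56.1 | 18.7 |
| summer | 3.00 | 30.0 | 53.0 |
| summer | 10.0 | 53.8 | 14.5 |
| summer | 15.0 | 58.8 | 6.8 |
| summer | 25.0 | 61.4 | 2.0 |
| summer | 40.0 | 66.0 | 1.0 |
| summer | 50.0 | 64.3 | 1.3 |
| dusk | 8.00 | 40.4 | 50.3 |
| dusk | 12.0 | 51.5 | 37.7 |
| dusk | 20.0 | 68.2 | 19.6 |
| dusk | 40.0 | 79.3 | 5.4 |
| dusk | 60.0 | 82.8 | 0.8 |
| dusk | 120 | 83.8 | 1.4 |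

(readings scatter by 1 percentage point)

- what was read earlier has a scatter of 1 percentage point, one standard deviation
- what may be going on: first end groups + second end groups -> links + by-product; first end groups <-> dormant form

* the flask that comes out highest in amount of links, in percent of the first end groups charged, or "all alike" when all lie within 1.5 percentage points (Tuesday's / Sunday's / Monday's / Thursday's / Saturday's / all alike)
* links at the end, in percent of the first end groups charged, Tuesday's
* links at the end, in percent of the first end groups charged, Sunday's
* links at the end, in percent of the first end groups charged, Monday's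
* links at the end, in percent of the first end groups charged, Thursday's
* links at the end, in percent of the first end groups charged, Saturday's

The decision is which charging order to run next. A free first end group has two exits, and the reckoning below, which is my own, compares them.

1. Let [B] be the concentration of second end groups. Links form in proportion to [B], while the dormant form does not depend on it. The slow return from the dormant form is left out as a small correction.

2. The summer run at 3.00 min reads 30.0% links and 53.0% first end groups, so the dormant form stands at 17.0%. With [B] averaging 0.0655 M, this gives B* = 0.0371 M, the level of second end groups at which both exits run equally fast. The link share of what reacts, the selectivity, is f = [B]/([B] + B*). The same reading of the winter run at 15.0 min gives 0.0199 M, which is lower than the summer reading.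

3. The summer run's loss of first end groups gives 0.212 min⁻¹, of which the dormant exit takes 0.0765 min⁻¹.

4. In Tuesday's, the feed, counted without what links consume, brings [B] up to B* at 21.2 min. Links do consume second end groups, so up to then [B] averages under B*/2 and f stays below a third. On this count about 8.76% of the first end groups is still free by then, and links by then come to under about 30.4%.

5. Sunday's opens at f = 41.4%, and f falls from there until the last portion at 30 min.

6. Saturday's, reckoned at an average [B] near 0.0400 M, has f of 51.9%.

7. Monday's and Thursday's, with the cold counted as idle, have 10.0 min warm at the same f. That leaves 20.4% free and gives links of 41.3%.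

So Saturday's is the run to make.

The forecast, which sits above my cold figure, gives 29%, 36%, 45%, 47% and 52% for Tuesday's, Sunday's, Monday's, Thursday's and Saturday's, with Saturday's highest, since “Saturday's keeps second end groups in excess throughout”.

The flask gives 28.5%, 36.3%, 44.8%, 46.5% and 51.3% in that order, with Saturday's highest.

    first end groups + second end groups → links + by-product (k = 2.22 L mol⁻¹ min⁻¹, Ea = 56.0 kJ mol⁻¹)
    first end groups ⇌ dormant form (K = 14.0, k = 0.0771 min⁻¹, Ea = 84.0 kJ mol⁻¹, ΔH = −18.0 kJ mol⁻¹)
    (constants at 25 °C)

Tuesday's at 20.0 min holds 19.1% links against 66.6% dormant form, a link share of 22.3%, under a third. The repeat of Tuesday's at 10 °C takes the winter reading of B*, so its crossing, counted from the feed without consumption, moves to 11.4 min, earlier than the same count for Tuesday's. That flask ends with 36.3% links against 32.5% dormant form, and 31% of the first end groups is still free at 40.0 min.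

The earlier runs and the new flask come from a simulation for substances that don't exist.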